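A closed, stirred vessel at constant volume and temperature is charged with substrate and other conformer, and it yields target and isomer of the product A.

- epsilon: substrate 0.50 M; other conformer 0.10 M; run made earlier
- flask: substrate 1.0 M; other conformer 0.100 M; time 10 min

- epsilon (time / min: target / %, isomer of the product A / %, substrate / %): 0.200: 16.4, 38.6, 33.6; 0.667: 23.7, 57.7, 3.5; 1.00: 23.7, 59.4, 0.3; 1.50: 22.4, 59.3, 0.3; 2.50: 19.6, 60.0, 0; 3.00: 17.9, 59.9, 0

(readings scatter by 0.3 percentage points)

- ratio of target to isomer of the product A at 0.50 s
- ratio of target to isomer of the product A at 15 s
- ratio of target to isomer of the product A at 10 min
- which of target and isomer of the product A there is more of at 10 min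



Take the main step first. In the earlier run substrate falls from 33.6% at 0.200 min to 3.5% at 0.667 min, a reading of 4.84 /min as a first-order constant. Target and isomer of the product A rise together, with a ratio of 0.425 at the first reading and 0.399 at 1.00 min. The reckoning here takes a ratio near that for the new flask at 0.50 s and 15 s.

Now add the loss. Once substrate reads 0.3%, isomer of the product A stays near 59.9%, while target falls from 23.7% to 17.9% at 3.00 min. Taken as first-order, that fall gives the loss constant of target, the net fraction of target lost per minute once substrate has fallen that far: a reading of 0.140 /min. While substrate lasts, its constant is far larger than this one, so target climbs; afterwards the ratio follows the loss.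

Last comes the charge. The new flask has twice the substrate of the earlier run, but a first-order constant contains no concentration. The reckoning here therefore carries the ratio at 1.00 min and the loss constant across unchanged. Decayed over the remaining 9.00 min, the ratio becomes 0.113, with isomer of the product A ahead.

The forecast gives 0.43 at 0.50 s, 0.43 at 15 s and 0.03 at 10 min, with isomer of the product A ahead. Its late figure is lower than the reckoning here, and rests on a loss that speeds up, which “suggests autocatalysis”.

The flask gives 0.390, 0.460 and 0.124, and isomer of the product A leads at 10 min, with 58.5% against 7.25% of target.

    other conformer → isomer of the product A (k = 1.20 /s)
    target ⇌ isomer of the product B (K = 0.460, k = 0.300 /s)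
    target → over-reaction product (k = 0.00330 /s)
    other conformer ⇌ third conformer (K = 8.40, k = 0.0390 /s)
    substrate ⇌ other conformer (K = 0.0650, k = 0.130 /s)
    substrate → target (k = 0.0350 /s)
    third conformer → third product (k = 0.0180 /s)

Early in this flask, part of the ratio comes from the return of other conformer to substrate: the run without that return gives 0.260 at 0.50 s rather than 0.390. Part of the late fall in this flask is the path from target to over-reaction product: the run without that path ends at 0.468 rather than 0.124. Carried forward, the loss constant takes this flask's 24.3% of target at 1.00 min to 6.89% at 10.0 min, where 7.25% stands. The same reckoning of 0.113 contains no charge of other conformer, and the neighbour flask charged with 0.040 M of it ends at 0.128.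

The numbers in the tables stem from a simulated flask from invented constants, noise included.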